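**Retrosynthetic overview**
1. The C8 acetate and C11 angelate go on last. The C11 methyl/carbinol pair comes from methylation, then convex-face hydroxylation, of the enolate of the cis-fused γ-lactone (ring B, formed second, by oxidative lactonisation of a 6,12-diol).
2. The ten-membered carbocycle (ring A, formed first) is closed at C2–C3 by intramolecular alkylation of a (Z)-allylic sulfone carbanion with an (E)-allylic bromide, followed by reductive desulfonylation.
3. In the open chain, C4=C5 (E) comes from a stabilised Wittig reaction on the C5 aldehyde, C1=C10 (Z) from syn-carbocupration of an ynoate, and C8–C9 from Felkin-controlled propargylation of the C8 aldehyde.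
4. C7 is set by Fráter–Seebach anti-allylation of a β-hydroxy ester whose carbinol (C6, first stereocentre) comes from ketoreductase reduction of an achiral β-keto ester.

Assumption: the target is taken exactly as the SMILES encodes it (6,7-cis-fused lactone, 6S,7R,8S,11S, 1(10)Z,4E, ester = angelate); positions are cited in germacrane numbering (C12 lactone carbonyl, lactone O on C6, OAc on C8, angelate on C11); PMB = 4-methoxybenzyl, TBS = tert-butyldimethylsilyl; small reagents that donate atoms are given with SMILES on their own line and carry no number.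

**Route**

Step 1
Reactants: 1 ethyl 4-chloro-3-oxobutanoate
Product: 2 ethyl 4-[(4-methoxybenzyl)oxy]-3-oxobutanoate
Conditions: NaH (2.2 equiv), 4-methoxybenzyl alcohol, THF, 0 °C to rt; aq. HCl work-up
Reagents that add atoms: 4-methoxybenzyl alcohol, COc1ccc(CO)cc1
Why: Williamson etherification in which the sodium alkoxide displaces the primary chloride while the second equivalent of NaH holds the β-keto ester as its enolate; no stereocentre is involved.

Step 2
Reactants: 2 β-keto ester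
Product: 3 ethyl (3R)-3-hydroxy-4-[(4-methoxybenzyl)oxy]butanoate
Conditions: (R)-selective ketoreductase (NADPH-dependent carbonyl reductase), NADP+ (cat.), propan-2-ol (10% v/v), phosphate buffer pH 7, 30 °C
Reagents that add atoms: none
Why: Enzymatic asymmetric ketone reduction (biocatalytic transfer hydrogenation) in which the active site delivers hydride to one face of the prochiral ketone, setting C6 as the first stereocentre in high ee.

Step 3
Reactants: 3 β-hydroxy ester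
Product: 5 ethyl (2S,3R)-2-allyl-3-hydroxy-4-[(4-methoxybenzyl)oxy]butanoate, via dilithium dianion 4 (not isolated)
Conditions: LiN(iPr)2 (2.2 equiv), THF, −78 to −20 °C; allyl bromide, DMPU, −78 to −10 °C
Reagents that add atoms: allyl bromide, C=CCBr
Why: Fráter–Seebach alkylation, in which the chelated alkoxide-enolate is allylated anti to the C6 substituent, giving the 6,7-anti relationship (C7) that later becomes the cis ring fusion.

Step 4
Reactants: 5 allylated hydroxy ester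
Product: 6 ethyl (2S)-2-[(4R)-2-(4-methoxyphenyl)-1,3-dioxolan-4-yl]pent-4-enoate (both acetal epimers)
Conditions: DDQ (1.2 equiv), 4 Å molecular sieves, CH2Cl2, 0 °C
Reagents that add atoms: none
Why: Oxidative acetalisation, in which DDQ oxidises the PMB ether to an oxocarbenium ion that is trapped by the neighbouring C6 hydroxyl, tying O5 and O6 into one acetal without touching C6 or C7.

Step 5
Reactants: 6 acetal ester
Product: 7 (2R)-2-[(4R)-2-(4-methoxyphenyl)-1,3-dioxolan-4-yl]pent-4-en-1-ol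
Conditions: LiAlH4, THF, 0 °C
Reagents that add atoms: none
Why: Hydride reduction of the ester to the primary alcohol; the acetal and the stereocentres are inert to LiAlH4.

Step 6
Reactants: 7 primary alcohol
Product: 8 (2S)-2-[(4R)-2-(4-methoxyphenyl)-1,3-dioxolan-4-yl]pent-4-enal
Conditions: Dess–Martin periodinane, NaHCO3, CH2Cl2, 0 °C to rt; used at once
Reagents that add atoms: none
Why: Buffered Dess–Martin oxidation gives the α-branched C8 aldehyde without epimerising C7.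

Step 7
Reactants: 8 aldehyde
Product: 9 (4S,5R)-5-[(4R)-2-(4-methoxyphenyl)-1,3-dioxolan-4-yl]oct-7-en-1-yn-4-ol
Conditions: Bu3SnCH=C=CH2, BF3·OEt2, CH2Cl2, −78 °C
Reagents that add atoms: tributyl(propa-1,2-dien-1-yl)stannane, CCCC[Sn](CCCC)(CCCC)C=C=C
Why: Lewis-acid-promoted SE2' propargylation through an open transition state, in which Felkin–Anh attack anti to the dioxolanyl group is reinforced by 1,3-anti induction from the β-oxygen, sets C8 (S) syn to the C7 branch.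

Step 8
Reactants: 9 homopropargylic alcohol
Product: 10 (4S,5S)-5-[(tert-butyldimethylsilyl)oxy]-4-[(4R)-2-(4-methoxyphenyl)-1,3-dioxolan-4-yl]oct-1-en-7-yne
Conditions: TBSOTf, 2,6-lutidine, CH2Cl2, −78 to 0 °C
Reagents that add atoms: tert-butyldimethylsilyl trifluoromethanesulfonate, CC(C)(C)[Si](C)(C)OS(=O)(=O)C(F)(F)F
Why: Silylation of the secondary C8 hydroxyl with the reactive triflate gives a robust ether that survives to the end of the route.

Step 9
Reactants: 10 silyl ether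
Product: 13 (3S,4S)-4-[(tert-butyldimethylsilyl)oxy]-3-[(4R)-2-(4-methoxyphenyl)-1,3-dioxolan-4-yl]hept-6-yn-1-ol, via vicinal diol 11 (not isolated), via aldehyde 12 (not isolated)
Conditions: OsO4 (2 mol%), NaIO4, 2,6-lutidine, dioxane/H2O, rt; then NaBH4, EtOH, 0 °C
Reagents that add atoms: osmium tetroxide, O=[Os](=O)(=O)=O; sodium periodate, [Na+].[O-]I(=O)(=O)=O
Why: Lemieux–Johnson cleavage of the only alkene (the terminal alkyne is inert to OsO4) followed by borohydride reduction turns the allyl group into the C11–C12 hydroxyethyl arm.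

Step 10
Reactants: 13 primary alcohol
Product: 14 (4S,5S)-4-[(tert-butyldimethylsilyl)oxy]-7-[(4-methoxybenzyl)oxy]-5-[(4R)-2-(4-methoxyphenyl)-1,3-dioxolan-4-yl]hept-1-yne
Conditions: NaH, 4-methoxybenzyl chloride, Bu4NI (cat.), THF/DMF, 0 °C to rt
Reagents that add atoms: 4-methoxybenzyl chloride, COc1ccc(CCl)cc1
Why: Williamson etherification masks O12 with the same group that will later sit on O6, so both can be removed together.

Step 11
Reactants: 14 terminal alkyne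
Product: 16 methyl (5S,6S)-5-[(tert-butyldimethylsilyl)oxy]-8-[(4-methoxybenzyl)oxy]-6-[(4R)-2-(4-methoxyphenyl)-1,3-dioxolan-4-yl]oct-2-ynoate, via lithium acetylide 15 (not isolated)
Conditions: n-BuLi, THF, −78 °C; ClCO2Me, −78 to 0 °C
Reagents that add atoms: methyl chloroformate, COC(=O)Cl
Why: Acetylide acylation installs C2 as an ester and activates the alkyne for conjugate addition.

Step 12
Reactants: 16 ynoate
Product: 17 methyl (2Z,5S,6S)-5-[(tert-butyldimethylsilyl)oxy]-8-[(4-methoxybenzyl)oxy]-6-[(4R)-2-(4-methoxyphenyl)-1,3-dioxolan-4-yl]-3-methyloct-2-enoate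
Conditions: Me2CuLi (from MeLi and CuI), THF, −78 °C; MeOH quench at −78 °C
Reagents that add atoms: lithium dimethylcuprate, [Li+].C[Cu-]C
Why: Syn-carbocupration (conjugate addition) with low-temperature protonation places the new methyl and the hydrogen cis, fixing C1=C10 as Z (C9 cis to C2).

Step 13
Reactants: 17 (Z)-enoate
Product: 18 (2Z,5S,6S)-5-[(tert-butyldimethylsilyl)oxy]-8-[(4-methoxybenzyl)oxy]-6-[(4R)-2-(4-methoxyphenyl)-1,3-dioxolan-4-yl]-3-methyloct-2-en-1-ol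
Conditions: iBu2AlH (2.5 equiv), CH2Cl2, −78 °C
Reagents that add atoms: none
Why: 1,2-Reduction of the enoate to the allylic alcohol at −78 °C, where the benzylidene acetal is not yet opened and the Z olefin is untouched.

Step 14
Reactants: 18 (Z)-allylic alcohol
Product: 20 (2Z,5S,6S)-5-[(tert-butyldimethylsilyl)oxy]-8-[(4-methoxybenzyl)oxy]-6-[(4R)-2-(4-methoxyphenyl)-1,3-dioxolan-4-yl]-3-methyl-1-(phenylsulfonyl)oct-2-ene, via allylic bromide 19 (not isolated)
Conditions: CBr4, PPh3, 2,6-lutidine, CH2Cl2, 0 °C; then PhSO2Na, DMF, rt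
Reagents that add atoms: carbon tetrabromide (bromine of 19), BrC(Br)(Br)Br; sodium benzenesulfinate, [Na+].[O-]S(=O)c1ccccc1
Why: Appel bromination followed by SN2 S-alkylation of the sulfinate at the primary allylic carbon gives the sulfone with retention of the Z geometry.

Step 15
Reactants: 20 allylic sulfone
Product: 21 (2R,3S,4S,6Z)-4-[(tert-butyldimethylsilyl)oxy]-2-[(4-methoxybenzyl)oxy]-3-{2-[(4-methoxybenzyl)oxy]ethyl}-6-methyl-8-(phenylsulfonyl)oct-6-en-1-ol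
Conditions: iBu2AlH (4 equiv), CH2Cl2, −78 to 0 °C
Reagents that add atoms: none
Why: Regioselective reductive opening of the 4-methoxybenzylidene acetal, in which aluminium binds the less hindered primary oxygen so that hydride delivery leaves the PMB ether on O6 and frees the C5 alcohol.

Step 16
Reactants: 21 primary alcohol
Product: 22 (2R,3S,4S,6Z)-4-[(tert-butyldimethylsilyl)oxy]-2-[(4-methoxybenzyl)oxy]-3-{2-[(4-methoxybenzyl)oxy]ethyl}-6-methyl-8-(phenylsulfonyl)oct-6-enal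
Conditions: Dess–Martin periodinane, NaHCO3, CH2Cl2, 0 °C to rt; used at once
Reagents that add atoms: none
Why: Mild buffered Dess–Martin oxidation gives the α-alkoxy C5 aldehyde without epimerising C6.

Step 17
Reactants: 22 aldehyde
Product: 23 ethyl (2E,4S,5S,6S,8Z)-6-[(tert-butyldimethylsilyl)oxy]-4-[(4-methoxybenzyl)oxy]-5-{2-[(4-methoxybenzyl)oxy]ethyl}-2,8-dimethyl-10-(phenylsulfonyl)deca-2,8-dienoate
Conditions: Ph3P=C(CH3)CO2Et, CH2Cl2, rt
Reagents that add atoms: ethyl 2-(triphenylphosphoranylidene)propanoate, CCOC(=O)C(C)=P(c1ccccc1)(c1ccccc1)c1ccccc1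
Why: Wittig olefination with a stabilised, base-free ylide gives the (E)-trisubstituted C4=C5 olefin and does not deprotonate the sulfone.

Step 18
Reactants: 23 (E)-enoate
Product: 24 (2E,4S,5S,6S,8Z)-6-[(tert-butyldimethylsilyl)oxy]-4-[(4-methoxybenzyl)oxy]-5-{2-[(4-methoxybenzyl)oxy]ethyl}-2,8-dimethyl-10-(phenylsulfonyl)deca-2,8-dien-1-ol
Conditions: iBu2AlH (2.5 equiv), CH2Cl2, −78 °C
Reagents that add atoms: none
Why: 1,2-Reduction of the enoate to the (E)-allylic alcohol at C3; sulfone, ethers and olefin geometry are unaffected.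

Step 19
Reactants: 24 (E)-allylic alcohol
Product: 25 (2E,4S,5S,6S,8Z)-1-bromo-6-[(tert-butyldimethylsilyl)oxy]-4-[(4-methoxybenzyl)oxy]-5-{2-[(4-methoxybenzyl)oxy]ethyl}-2,8-dimethyl-10-(phenylsulfonyl)deca-2,8-diene
Conditions: CBr4, PPh3, CH2Cl2, −20 °C; rapid filtration, used at once
Reagents that add atoms: carbon tetrabromide, BrC(Br)(Br)Br
Why: Appel reaction converts the primary allylic alcohol into the bromide under neutral conditions without allylic transposition.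

Step 20
Reactants: 25 bromo sulfone
Product: 27 (1E,5Z,8S,9S,10S)-8-[(tert-butyldimethylsilyl)oxy]-10-[(4-methoxybenzyl)oxy]-9-{2-[(4-methoxybenzyl)oxy]ethyl}-2,6-dimethyl-4-(phenylsulfonyl)cyclodeca-1,5-diene (both C4 epimers), via sulfonyl carbanion 26 (not isolated)
Conditions: KN(SiMe3)2 (1.2 equiv), THF, 0.002 M, slow addition of 25, −78 to −20 °C
Reagents that add atoms: none
Why: Intramolecular SN2 alkylation of the α-sulfonyl allyl carbanion by the primary allylic bromide under high dilution closes ring A at C2–C3, a bond with no stereochemical demand, and the new sulfone-bearing centre is removed in the next step.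

Step 21
Reactants: 27 macrocyclic sulfone
Product: 28 (1E,5Z,8S,9S,10S)-8-[(tert-butyldimethylsilyl)oxy]-10-[(4-methoxybenzyl)oxy]-9-{2-[(4-methoxybenzyl)oxy]ethyl}-2,6-dimethylcyclodeca-1,5-diene
Conditions: PdCl2(dppp) (10 mol%), LiBHEt3 (3 equiv), THF, 0 °C
Reagents that add atoms: none
Why: Palladium-catalysed reductive desulfonylation, in which hydride is delivered to the less substituted terminus (C2) of the π-allyl complex, so C1=C10 stays in place and stays Z because syn/anti exchange would need a tertiary σ-palladium species.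

Step 22
Reactants: 28 bis-PMB ether
Product: 29 (1S,2E,6Z,9S,10S)-9-[(tert-butyldimethylsilyl)oxy]-10-(2-hydroxyethyl)-3,7-dimethylcyclodeca-2,6-dien-1-ol
Conditions: DDQ (3 equiv), CH2Cl2/pH 7 buffer (10:1), 0 °C
Reagents that add atoms: none
Why: Oxidative cleavage of both PMB ethers under neutral conditions frees O6 and O12 together while the TBS ether on O8 stays.

Step 23
Reactants: 29 diol
Product: 32 (3aS,4S,6Z,10E,11aS)-4-[(tert-butyldimethylsilyl)oxy]-6,10-dimethyl-3a,4,5,8,9,11a-hexahydrocyclodeca[b]furan-2(3H)-one, via hydroxy aldehyde 30 (not isolated), via lactol 31 (not isolated)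
Conditions: TEMPO (20 mol%), PhI(OAc)2 (3 equiv), CH2Cl2, rt
Reagents that add atoms: none
Why: Nitroxyl-catalysed oxidation of the primary alcohol, lactol formation with the C6 hydroxyl and further oxidation closes ring B, with the cis fusion fixed by the existing C6 and C7 configurations.

Step 24
Reactants: 32 lactone
Product: 34 (3aS,4S,6Z,10E,11aS)-4-[(tert-butyldimethylsilyl)oxy]-3,6,10-trimethyl-3a,4,5,8,9,11a-hexahydrocyclodeca[b]furan-2(3H)-one (C3 epimers), via lithium enolate 33 (not isolated)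
Conditions: LiN(iPr)2 (1.1 equiv), THF, −78 °C; MeI, −78 to −40 °C
Reagents that add atoms: iodomethane, CI
Why: Lactone enolate alkylation introduces C13, and the C11 configuration formed here does not matter because the next step re-forms the enolate.

Step 25
Reactants: 34 α-methyl lactone
Product: 36 (3S,3aS,4S,6Z,10E,11aS)-4-[(tert-butyldimethylsilyl)oxy]-3-hydroxy-3,6,10-trimethyl-3a,4,5,8,9,11a-hexahydrocyclodeca[b]furan-2(3H)-one, via potassium enolate 35 (not isolated)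
Conditions: KN(SiMe3)2 (1.3 equiv), THF, −78 °C; racemic 2-(phenylsulfonyl)-3-phenyloxaziridine, −78 °C
Reagents that add atoms: 2-(phenylsulfonyl)-3-phenyloxaziridine, O=S(=O)(N1OC1c1ccccc1)c1ccccc1
Why: Davis enolate hydroxylation delivers oxygen to the convex face, anti to C8 and C5 (both on the other face of the cis-fused lactone), giving the 11S tertiary alcohol with the methyl cis to C8.

Step 26
Reactants: 36 tertiary α-hydroxy lactone
Product: 38 (3S,3aS,4S,6Z,10E,11aS)-4-[(tert-butyldimethylsilyl)oxy]-3,6,10-trimethyl-2-oxo-2,3,3a,4,5,8,9,11a-octahydrocyclodeca[b]furan-3-yl (2Z)-2-methylbut-2-enoate, via lithium alkoxide 37 (not isolated)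
Conditions: LiN(SiMe3)2 (1.2 equiv), THF, −78 °C; angelic anhydride, −78 to 0 °C
Reagents that add atoms: (2Z)-2-methylbut-2-enoic anhydride, C/C=C(/C)C(=O)OC(=O)/C(C)=C\C
Why: O-acylation of the preformed lithium alkoxide with the anhydride at low temperature transfers the angeloyl group to the hindered tertiary oxygen without Z-to-E isomerisation.

Step 27
Reactants: 38 silyl ether angelate
Product: 39 (3S,3aR,4S,6Z,10E,11aS)-4-hydroxy-3,6,10-trimethyl-2-oxo-2,3,3a,4,5,8,9,11a-octahydrocyclodeca[b]furan-3-yl (2Z)-2-methylbut-2-enoate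
Conditions: HF·pyridine, pyridine, THF, 0 °C to rt
Reagents that add atoms: none
Why: Buffered fluoride desilylation frees the C8 hydroxyl without base, so the angelate, the lactone (no translactonisation) and the 1,5-diene are preserved.

Step 28
Reactants: 39 C8 alcohol
Product: 40 (3S,3aR,4S,6Z,10E,11aS)-4-(acetyloxy)-3,6,10-trimethyl-2-oxo-2,3,3a,4,5,8,9,11a-octahydrocyclodeca[b]furan-3-yl (2Z)-2-methylbut-2-enoate (CNP0148966.1)
Conditions: Ac2O, pyridine, DMAP (cat.), CH2Cl2, 0 °C to rt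
Reagents that add atoms: acetic anhydride, CC(=O)OC(C)=O
Why: DMAP-catalysed acetylation of the only free (secondary) hydroxyl proceeds with retention at C8 and gives the target.

**Compound list**

1 | ethyl 4-chloro-3-oxobutanoate | CCOC(=O)CC(=O)CCl | starting material
2 | ethyl 4-[(4-methoxybenzyl)oxy]-3-oxobutanoate | CCOC(=O)CC(=O)COCc1ccc(OC)cc1 | intermediate
3 | ethyl (3R)-3-hydroxy-4-[(4-methoxybenzyl)oxy]butanoate | CCOC(=O)C[C@@H](O)COCc1ccc(OC)cc1 | intermediate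
4 | dilithium alkoxide-enolate (dianion) of 3 | [Li+].[Li+].CCOC([O-])=C[C@@H]([O-])COCc1ccc(OC)cc1 | intermediate
5 | ethyl (2S,3R)-2-allyl-3-hydroxy-4-[(4-methoxybenzyl)oxy]butanoate | CCOC(=O)[C@@H](CC=C)[C@@H](O)COCc1ccc(OC)cc1 | intermediate
6 | ethyl (2S)-2-[(4R)-2-(4-methoxyphenyl)-1,3-dioxolan-4-yl]pent-4-enoate (acetal epimers) | CCOC(=O)[C@@H](CC=C)[C@@H]1COC(c2ccc(OC)cc2)O1 | intermediate
7 | (2R)-2-[(4R)-2-(4-methoxyphenyl)-1,3-dioxolan-4-yl]pent-4-en-1-ol | OC[C@@H](CC=C)[C@@H]1COC(c2ccc(OC)cc2)O1 | intermediate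
8 | (2S)-2-[(4R)-2-(4-methoxyphenyl)-1,3-dioxolan-4-yl]pent-4-enal | O=C[C@@H](CC=C)[C@@H]1COC(c2ccc(OC)cc2)O1 | intermediate
9 | (4S,5R)-5-[(4R)-2-(4-methoxyphenyl)-1,3-dioxolan-4-yl]oct-7-en-1-yn-4-ol | C#CC[C@H](O)[C@@H](CC=C)[C@@H]1COC(c2ccc(OC)cc2)O1 | intermediate
10 | (4S,5S)-5-[(tert-butyldimethylsilyl)oxy]-4-[(4R)-2-(4-methoxyphenyl)-1,3-dioxolan-4-yl]oct-1-en-7-yne | C#CC[C@H](O[Si](C)(C)C(C)(C)C)[C@@H](CC=C)[C@@H]1COC(c2ccc(OC)cc2)O1 | intermediate
11 | (4S,5S)-5-[(tert-butyldimethylsilyl)oxy]-4-[(4R)-2-(4-methoxyphenyl)-1,3-dioxolan-4-yl]oct-7-yne-1,2-diol (C2 epimers) | C#CC[C@H](O[Si](C)(C)C(C)(C)C)[C@@H](CC(O)CO)[C@@H]1COC(c2ccc(OC)cc2)O1 | intermediate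
12 | (3S,4S)-4-[(tert-butyldimethylsilyl)oxy]-3-[(4R)-2-(4-methoxyphenyl)-1,3-dioxolan-4-yl]hept-6-ynal | C#CC[C@H](O[Si](C)(C)C(C)(C)C)[C@@H](CC=O)[C@@H]1COC(c2ccc(OC)cc2)O1 | intermediate
13 | (3S,4S)-4-[(tert-butyldimethylsilyl)oxy]-3-[(4R)-2-(4-methoxyphenyl)-1,3-dioxolan-4-yl]hept-6-yn-1-ol | C#CC[C@H](O[Si](C)(C)C(C)(C)C)[C@@H](CCO)[C@@H]1COC(c2ccc(OC)cc2)O1 | intermediate
14 | (4S,5S)-4-[(tert-butyldimethylsilyl)oxy]-7-[(4-methoxybenzyl)oxy]-5-[(4R)-2-(4-methoxyphenyl)-1,3-dioxolan-4-yl]hept-1-yne | C#CC[C@H](O[Si](C)(C)C(C)(C)C)[C@@H](CCOCc3ccc(OC)cc3)[C@@H]1COC(c2ccc(OC)cc2)O1 | intermediate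
15 | lithium acetylide of 14 | [Li+].[C-]#CC[C@H](O[Si](C)(C)C(C)(C)C)[C@@H](CCOCc3ccc(OC)cc3)[C@@H]1COC(c2ccc(OC)cc2)O1 | intermediate
16 | methyl (5S,6S)-5-[(tert-butyldimethylsilyl)oxy]-8-[(4-methoxybenzyl)oxy]-6-[(4R)-2-(4-methoxyphenyl)-1,3-dioxolan-4-yl]oct-2-ynoate | COC(=O)C#CC[C@H](O[Si](C)(C)C(C)(C)C)[C@@H](CCOCc3ccc(OC)cc3)[C@@H]1COC(c2ccc(OC)cc2)O1 | intermediate
17 | methyl (2Z,5S,6S)-5-[(tert-butyldimethylsilyl)oxy]-8-[(4-methoxybenzyl)oxy]-6-[(4R)-2-(4-methoxyphenyl)-1,3-dioxolan-4-yl]-3-methyloct-2-enoate | COC(=O)/C=C(/C)C[C@H](O[Si](C)(C)C(C)(C)C)[C@@H](CCOCc3ccc(OC)cc3)[C@@H]1COC(c2ccc(OC)cc2)O1 | intermediate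
18 | (2Z,5S,6S)-5-[(tert-butyldimethylsilyl)oxy]-8-[(4-methoxybenzyl)oxy]-6-[(4R)-2-(4-methoxyphenyl)-1,3-dioxolan-4-yl]-3-methyloct-2-en-1-ol | OC/C=C(/C)C[C@H](O[Si](C)(C)C(C)(C)C)[C@@H](CCOCc3ccc(OC)cc3)[C@@H]1COC(c2ccc(OC)cc2)O1 | intermediate
19 | (2Z,5S,6S)-1-bromo-5-[(tert-butyldimethylsilyl)oxy]-8-[(4-methoxybenzyl)oxy]-6-[(4R)-2-(4-methoxyphenyl)-1,3-dioxolan-4-yl]-3-methyloct-2-ene | BrC/C=C(/C)C[C@H](O[Si](C)(C)C(C)(C)C)[C@@H](CCOCc3ccc(OC)cc3)[C@@H]1COC(c2ccc(OC)cc2)O1 | intermediate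
20 | (2Z,5S,6S)-5-[(tert-butyldimethylsilyl)oxy]-8-[(4-methoxybenzyl)oxy]-6-[(4R)-2-(4-methoxyphenyl)-1,3-dioxolan-4-yl]-3-methyl-1-(phenylsulfonyl)oct-2-ene | O=S(=O)(c4ccccc4)C/C=C(/C)C[C@H](O[Si](C)(C)C(C)(C)C)[C@@H](CCOCc3ccc(OC)cc3)[C@@H]1COC(c2ccc(OC)cc2)O1 | intermediate
21 | (2R,3S,4S,6Z)-4-[(tert-butyldimethylsilyl)oxy]-2-[(4-methoxybenzyl)oxy]-3-{2-[(4-methoxybenzyl)oxy]ethyl}-6-methyl-8-(phenylsulfonyl)oct-6-en-1-ol | O=S(=O)(c4ccccc4)C/C=C(/C)C[C@H](O[Si](C)(C)C(C)(C)C)[C@@H](CCOCc3ccc(OC)cc3)[C@@H](OCc2ccc(OC)cc2)CO | intermediate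
22 | (2R,3S,4S,6Z)-4-[(tert-butyldimethylsilyl)oxy]-2-[(4-methoxybenzyl)oxy]-3-{2-[(4-methoxybenzyl)oxy]ethyl}-6-methyl-8-(phenylsulfonyl)oct-6-enal | O=S(=O)(c4ccccc4)C/C=C(/C)C[C@H](O[Si](C)(C)C(C)(C)C)[C@@H](CCOCc3ccc(OC)cc3)[C@@H](OCc2ccc(OC)cc2)C=O | intermediate
23 | ethyl (2E,4S,5S,6S,8Z)-6-[(tert-butyldimethylsilyl)oxy]-4-[(4-methoxybenzyl)oxy]-5-{2-[(4-methoxybenzyl)oxy]ethyl}-2,8-dimethyl-10-(phenylsulfonyl)deca-2,8-dienoate | O=S(=O)(c4ccccc4)C/C=C(/C)C[C@H](O[Si](C)(C)C(C)(C)C)[C@@H](CCOCc3ccc(OC)cc3)[C@@H](OCc2ccc(OC)cc2)/C=C(\C)C(=O)OCC | intermediate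
24 | (2E,4S,5S,6S,8Z)-6-[(tert-butyldimethylsilyl)oxy]-4-[(4-methoxybenzyl)oxy]-5-{2-[(4-methoxybenzyl)oxy]ethyl}-2,8-dimethyl-10-(phenylsulfonyl)deca-2,8-dien-1-ol | O=S(=O)(c4ccccc4)C/C=C(/C)C[C@H](O[Si](C)(C)C(C)(C)C)[C@@H](CCOCc3ccc(OC)cc3)[C@@H](OCc2ccc(OC)cc2)/C=C(\C)CO | intermediate
25 | (2E,4S,5S,6S,8Z)-1-bromo-6-[(tert-butyldimethylsilyl)oxy]-4-[(4-methoxybenzyl)oxy]-5-{2-[(4-methoxybenzyl)oxy]ethyl}-2,8-dimethyl-10-(phenylsulfonyl)deca-2,8-diene | O=S(=O)(c4ccccc4)C/C=C(/C)C[C@H](O[Si](C)(C)C(C)(C)C)[C@@H](CCOCc3ccc(OC)cc3)[C@@H](OCc2ccc(OC)cc2)/C=C(\C)CBr | intermediate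
26 | potassium α-sulfonyl carbanion of 25 | [K+].O=S(=O)(c4ccccc4)[CH-]/C=C(/C)C[C@H](O[Si](C)(C)C(C)(C)C)[C@@H](CCOCc3ccc(OC)cc3)[C@@H](OCc2ccc(OC)cc2)/C=C(\C)CBr | intermediate
27 | (1E,5Z,8S,9S,10S)-8-[(tert-butyldimethylsilyl)oxy]-10-[(4-methoxybenzyl)oxy]-9-{2-[(4-methoxybenzyl)oxy]ethyl}-2,6-dimethyl-4-(phenylsulfonyl)cyclodeca-1,5-diene (C4 epimers) | COc1ccc(CO[C@H]2/C=C(\C)CC(S(=O)(=O)c4ccccc4)/C=C(/C)C[C@H](O[Si](C)(C)C(C)(C)C)[C@H]2CCOCc3ccc(OC)cc3)cc1 | intermediate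
28 | (1E,5Z,8S,9S,10S)-8-[(tert-butyldimethylsilyl)oxy]-10-[(4-methoxybenzyl)oxy]-9-{2-[(4-methoxybenzyl)oxy]ethyl}-2,6-dimethylcyclodeca-1,5-diene | COc1ccc(CO[C@H]2/C=C(\C)CC/C=C(/C)C[C@H](O[Si](C)(C)C(C)(C)C)[C@H]2CCOCc3ccc(OC)cc3)cc1 | intermediate
29 | (1S,2E,6Z,9S,10S)-9-[(tert-butyldimethylsilyl)oxy]-10-(2-hydroxyethyl)-3,7-dimethylcyclodeca-2,6-dien-1-ol | O[C@H]1/C=C(\C)CC/C=C(/C)C[C@H](O[Si](C)(C)C(C)(C)C)[C@H]1CCO | intermediate
30 | hydroxy aldehyde: 29 with the hydroxyethyl arm oxidised to CH2CHO | O[C@H]1/C=C(\C)CC/C=C(/C)C[C@H](O[Si](C)(C)C(C)(C)C)[C@H]1CC=O | intermediate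
31 | (3aS,4S,6Z,10E,11aS)-4-[(tert-butyldimethylsilyl)oxy]-6,10-dimethyl-2,3,3a,4,5,8,9,11a-octahydrocyclodeca[b]furan-2-ol (lactol, anomers) | C1C(O)O[C@H]2/C=C(\C)CC/C=C(/C)C[C@H](O[Si](C)(C)C(C)(C)C)[C@H]21 | intermediate
32 | (3aS,4S,6Z,10E,11aS)-4-[(tert-butyldimethylsilyl)oxy]-6,10-dimethyl-3a,4,5,8,9,11a-hexahydrocyclodeca[b]furan-2(3H)-one | C1C(=O)O[C@H]2/C=C(\C)CC/C=C(/C)C[C@H](O[Si](C)(C)C(C)(C)C)[C@H]21 | intermediate
33 | lithium enolate of 32 | C1=C([O-])O[C@H]2/C=C(\C)CC/C=C(/C)C[C@H](O[Si](C)(C)C(C)(C)C)[C@H]21.[Li+] | intermediate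
34 | (3aS,4S,6Z,10E,11aS)-4-[(tert-butyldimethylsilyl)oxy]-3,6,10-trimethyl-3a,4,5,8,9,11a-hexahydrocyclodeca[b]furan-2(3H)-one (C3 epimers) | CC1C(=O)O[C@H]2/C=C(\C)CC/C=C(/C)C[C@H](O[Si](C)(C)C(C)(C)C)[C@H]21 | intermediate
35 | potassium enolate of 34 | CC1=C([O-])O[C@H]2/C=C(\C)CC/C=C(/C)C[C@H](O[Si](C)(C)C(C)(C)C)[C@H]21.[K+] | intermediate
36 | (3S,3aS,4S,6Z,10E,11aS)-4-[(tert-butyldimethylsilyl)oxy]-3-hydroxy-3,6,10-trimethyl-3a,4,5,8,9,11a-hexahydrocyclodeca[b]furan-2(3H)-one | O[C@]1(C)C(=O)O[C@H]2/C=C(\C)CC/C=C(/C)C[C@H](O[Si](C)(C)C(C)(C)C)[C@H]21 | intermediate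
37 | lithium alkoxide of 36 | [Li+].[O-][C@]1(C)C(=O)O[C@H]2/C=C(\C)CC/C=C(/C)C[C@H](O[Si](C)(C)C(C)(C)C)[C@H]21 | intermediate
38 | (3S,3aS,4S,6Z,10E,11aS)-4-[(tert-butyldimethylsilyl)oxy]-3,6,10-trimethyl-2-oxo-2,3,3a,4,5,8,9,11a-octahydrocyclodeca[b]furan-3-yl (2Z)-2-methylbut-2-enoate | C/C=C(/C)C(=O)O[C@]1(C)C(=O)O[C@H]2/C=C(\C)CC/C=C(/C)C[C@H](O[Si](C)(C)C(C)(C)C)[C@H]21 | intermediate
39 | (3S,3aR,4S,6Z,10E,11aS)-4-hydroxy-3,6,10-trimethyl-2-oxo-2,3,3a,4,5,8,9,11a-octahydrocyclodeca[b]furan-3-yl (2Z)-2-methylbut-2-enoate | C/C=C(/C)C(=O)O[C@]1(C)C(=O)O[C@H]2/C=C(\C)CC/C=C(/C)C[C@H](O)[C@H]21 | intermediate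
40 | (3S,3aR,4S,6Z,10E,11aS)-4-(acetyloxy)-3,6,10-trimethyl-2-oxo-2,3,3a,4,5,8,9,11a-octahydrocyclodeca[b]furan-3-yl (2Z)-2-methylbut-2-enoate | C/C=C(/C)C(=O)O[C@]1(C)C(=O)O[C@H]2/C=C(\C)CC/C=C(/C)C[C@H](OC(C)=O)[C@H]21 | target

**Summary**

Total step count: 28. Longest linear sequence: 28 steps (fully linear from 1).

Steps most likely to fail, with fallbacks:

The ring closure in step 20 is the weakest point, because a ten-membered carbocycle is formed by a carbanion alkylation that competes with oligomerisation and elimination. The fallback sets out from allylic alcohol 24 and replaces the SN2 closure with a palladium-templated one. Methyl chloroformate and pyridine give (2E,4S,5S,6S,8Z)-6-[(tert-butyldimethylsilyl)oxy]-4-[(4-methoxybenzyl)oxy]-5-{2-[(4-methoxybenzyl)oxy]ethyl}-2,8-dimethyl-10-(phenylsulfonyl)deca-2,8-dien-1-yl methyl carbonate F1. Pd(PPh3)4 (10 mol%) in THF at 50 °C under high dilution then ionises it to the π-allyl complex; the methoxide set free deprotonates the allylic sulfone, and the sulfonyl carbanion attacks the less hindered C3 terminus (Tsuji–Trost macrocyclisation). The (E)-olefin is kept and the route is rejoined at macrocyclic sulfone 27.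

The desulfonylation in step 21 can fail by hydride delivery to the wrong allyl terminus or by loss of the Z geometry in the π-allyl palladium intermediate. The fallback sets out from 27 and abandons π-allyl/hydride chemistry for a dissolving-metal reduction (Li, EtNH2/THF, −78 °C). Electron transfer cleaves the C–S bond, the allyl anion is protonated at the secondary carbon C2, and the same conditions cleave both PMB ethers. Compound 28 is therefore bypassed and the route is rejoined at diol 29; this fallback makes no compound outside the list (F0).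

The acylation in step 26 can fail because the tertiary, α-carbonyl alkoxide is hindered and angelates isomerise to tiglates when forced. The fallback sets out from 36 and builds the angelate on the substrate instead of transferring it. DCC-mediated esterification with 2-[bis(2,2,2-trifluoroethoxy)phosphoryl]propanoic acid (which acylates hindered alcohols through its phosphonoketene) gives (3S,3aS,4S,6Z,10E,11aS)-4-[(tert-butyldimethylsilyl)oxy]-3,6,10-trimethyl-2-oxo-2,3,3a,4,5,8,9,11a-octahydrocyclodeca[b]furan-3-yl 2-[bis(2,2,2-trifluoroethoxy)phosphoryl]propanoate F2. Still–Gennari olefination (KN(SiMe3)2, 18-crown-6, acetaldehyde, THF, −78 °C) then forms the (Z)-2-methylbut-2-enoate directly and rejoins the route at 38.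

Further compounds

F1 | step 20 | (2E,4S,5S,6S,8Z)-6-[(tert-butyldimethylsilyl)oxy]-4-[(4-methoxybenzyl)oxy]-5-{2-[(4-methoxybenzyl)oxy]ethyl}-2,8-dimethyl-10-(phenylsulfonyl)deca-2,8-dien-1-yl methyl carbonate | O=S(=O)(c4ccccc4)C/C=C(/C)C[C@H](O[Si](C)(C)C(C)(C)C)[C@@H](CCOCc3ccc(OC)cc3)[C@@H](OCc2ccc(OC)cc2)/C=C(\C)COC(=O)OC
F0 | step 21 | none | none
F2 | step 26 | (3S,3aS,4S,6Z,10E,11aS)-4-[(tert-butyldimethylsilyl)oxy]-3,6,10-trimethyl-2-oxo-2,3,3a,4,5,8,9,11a-octahydrocyclodeca[b]furan-3-yl 2-[bis(2,2,2-trifluoroethoxy)phosphoryl]propanoate (epimers at the phosphonate carbon) | CC(C(=O)O[C@]1(C)C(=O)O[C@H]2/C=C(\C)CC/C=C(/C)C[C@H](O[Si](C)(C)C(C)(C)C)[C@H]21)P(=O)(OCC(F)(F)F)OCC(F)(F)F
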